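Begin with the leftover: ask what substrate still standing at the end of a run must become.

substrate 0.18 M; gas phase 31 mM (held); time 1.0 min

- the target and crystals and idle adduct together standing at 1.0 min, as a percentage of the substrate charged
- the change that raises the amount of target and crystals and idle adduct together at 1.0 min, in percent of the substrate charged most ("none" if none brings more than 2 percentage points) (eta / epsilon / beta / gamma / none)
- amount of target and crystals and idle adduct together at 1.0 min, in percent of the substrate charged, after epsilon

- what is said of target includes crystals and idle adduct
- crystals is a solid; its amount is given per volume of the solution
- at the start none of the gas is dissolved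
- run time (flask): 1.0 min

    crystals ⇌ target, rate k1*(cs1 - [target]) while solid is left; crystals form when [target] > cs1 (cs1 = 0.12 M, k1 = 0.315 /s)
    gas phase ⇌ dissolved gas, rate k2*(csat - [dissolved gas]) (k2 = 0.0454 /s, csat = 31 mM)
    dissolved gas + target ⇌ idle adduct, settled at all times (K3 = 584 /M)
    substrate → side product (k4 = 0.00741 /s)
    substrate + dissolved gas ⇌ target (K5 = 1200 /M, k5 = 0.745 /M/s)

The equilibrium constant of the gas addition times the charged substrate is 220, so the balance of that step lies on the side of target, and the side step competes for the same substrate. The question then is how fast the flask moves toward that end state.

Take the main step first, with gas transfer and nothing else. Charged substrate takes up dissolved gas at 0.134 /s, faster than transfer at 0.0454 /s, so set transfer equal to uptake. This gives c(dissolved gas) = 7.84 mM and target at 35.0% of the charge.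

Add the idle adduct. Count two gases per substrate converted, and call the level where transfer equals that uptake the gas level g: 4.49 mM. Here the adduct balance holds 2.62 adducts per free target, so 72.4% of the target is adduct, and a whole second gas is an overcount. Target falls to 20.1%.

Add the side step. Substrate now decays in pseudo-first-order fashion, through the side-step rate constant plus the rate constant of the gas addition times g. Reckon it at mid-run as 0.130 M, which lifts g to 5.87 mM. Gas starts from zero, so take a lag of 4.17 s off the forward route. The forward exponent a is then 0.244 and the side exponent b is 0.445. Give target the share a/(a+b) of the substrate consumed: 17.7%. Even counted wholly free, this target is below the solubility, so this reckoning forms no crystals and gives the two crystal changes nothing.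

Scale the gain with g at the charge: epsilon. Repeat the reckoning with saturation doubled: mid-run substrate 0.118 M, g 12.7 mM, forward exponent 0.526, and 33.7%.

The forecast gives 18.5% (16.5% to 20.5%), epsilon, and 34.5% (31% to 38%), on the ground that “the idle adduct takes up nearly a second gas per target formed”. Its first figure stands above this reckoning.

The simulation gives 18.4%, with epsilon best at 15 percentage points against 11 points for eta, and 33.9% after it. In this flask dissolved gas reads 0.00419 M at 0.100 min, close to the g reckoned for the charge, 4.49 mM.

Now take the neighbour flask charged with 0.045 M, read at the same time. There g at the charge is 12.5 mM and at mid-run 16.4 mM. The forward exponent is 0.590, which gives 36.8%. The simulation of that neighbour gives 35.0%.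

The numbers of this flask are invented; the run is a simulation.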